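**Plan**

1. Retrosynthesis, pyrone numbered O1–C2(=O)–C3–C4(OH)–C5–C6(styryl): cut the lactone bond O1–C2, then C2–C3 (C2 comes from methyl chloroformate), leaving a C3–C6 chain.
2. In that chain C4(O)–C5–C6(O) is a 1,3-dioxygenated three-carbon unit, which is what an isoxazole ring masks. Its C5–C6 bond is where the styryl half meets the terpene half, so the isoxazole is cut at C5–C6 and C4–O (retro-[3+2]) into (E)-cinnamonitrile oxide and a terpenyl propargyl alkyne.
3. The alkyne is traced back through aldehyde homologation, hydroboration of a vinyl group, methylation of an enol triflate and conjugate vinylation to (R)-cryptone, itself made from 3-methylbutanal and methyl vinyl ketone.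
4. Forward order: cyclohexene ring (Michael addition, aldol condensation), then the isoxazole (cycloaddition joining the two halves), then C2 by carboxylation, and last the pyrone ring by N–O cleavage, hydrolysis and lactonisation.
5. Stereochemistry: the isopropyl-bearing centre comes from an enantioselective organocatalytic Michael addition, the neighbouring ring centre from anti (trans) conjugate addition to cryptone, and the E-styryl alkene from cinnamaldehyde.

Key step: step 10

Assumption: the prolinol ether catalyst is taken to follow the usual steric-shielding enamine model, so the (R)-catalyst should give the (R)-aldehyde 3; if the sense were opposite, the enantiomeric catalyst would be used.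

**Step 1**
Reactants: 1 3-methylbutanal (isovaleraldehyde); 2 but-3-en-2-one (methyl vinyl ketone)
Product: 3 (2R)-5-oxo-2-(propan-2-yl)hexanal
Conditions: (R)-2-(methoxydiphenylmethyl)pyrrolidine (5 mol%), ethyl 3,4-dihydroxybenzoate (20 mol%), neat, 4 °C
Reagents that add atoms: none
Why: Enamine-catalysed asymmetric Michael addition of an aldehyde to an enone, in which the diphenyl(methoxy)methyl group shields one face of the (E)-enamine so that the enone is attacked from the open face and the isopropyl-bearing centre should form as R.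

**Step 2**
Reactants: 3 (2R)-5-oxo-2-(propan-2-yl)hexanal
Product: 4 (4R)-4-(propan-2-yl)cyclohex-2-en-1-one [(R)-cryptone]
Conditions: LiOH, i-PrOH, rt
Reagents that add atoms: none
Why: Intramolecular aldol condensation in which the methyl ketone enolate closes onto the aldehyde and the aldol loses water to the conjugated enone, the mild hydroxide/isopropanol medium being chosen so that the stereocentre (the γ-carbon of the enone) is not epimerised.

**Step 3**
Reactants: 4 (R)-cryptone
Product: 6 (3R,4R)-3-ethenyl-4-(propan-2-yl)cyclohex-1-en-1-yl trifluoromethanesulfonate, via bromomagnesium enolate 5 (not isolated)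
Conditions: CH2=CHMgBr (1.5 equiv), CuBr·SMe2 (0.2 equiv), THF, −78 → −40 °C; then N-(5-chloro-2-pyridyl)triflimide, −78 °C → rt
Reagents that add atoms: vinylmagnesium bromide, C=C[Mg]Br; N-(5-chloropyridin-2-yl)bis(trifluoromethanesulfonyl)imide, FC(F)(F)S(=O)(=O)N(c1ccc(Cl)cn1)S(=O)(=O)C(F)(F)F
Why: Copper-catalysed conjugate addition of the vinyl Grignard reagent, in which the vinyl group enters C3 anti to the C4 isopropyl group (the usual trans outcome for 4-alkylcyclohexenones) and so sets the second stereocentre, followed by O-triflation of the regiodefined enolate, which fixes the double bond between C1 and C2.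

**Step 4**
Reactants: 6 (3R,4R)-3-ethenyl-4-(propan-2-yl)cyclohex-1-en-1-yl trifluoromethanesulfonate
Product: 7 (3R,4R)-3-ethenyl-1-methyl-4-(propan-2-yl)cyclohex-1-ene
Conditions: MeMgBr (1.5 equiv), Fe(acac)3 (5 mol%), THF/NMP, −30 → 0 °C
Reagents that add atoms: methylmagnesium bromide, C[Mg]Br
Why: Iron-catalysed Kumada-type cross-coupling of an alkenyl triflate with a methyl Grignard reagent replaces the triflate by methyl without moving the double bond, and the short reaction at low temperature should leave the doubly allylic centre and the vinyl group untouched.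

**Step 5**
Reactants: 7 (3R,4R)-3-ethenyl-1-methyl-4-(propan-2-yl)cyclohex-1-ene
Product: 8 2-[(1R,6R)-3-methyl-6-(propan-2-yl)cyclohex-2-en-1-yl]ethan-1-ol
Conditions: 9-BBN, THF, 0 °C → rt; then NaOH, H2O2 (aq), 0 °C
Reagents that add atoms: hydrogen peroxide, OO
Why: Hydroboration–oxidation with the bulky dialkylborane is anti-Markovnikov and selective for the monosubstituted vinyl group over the trisubstituted ring alkene, giving the primary alcohol with both stereocentres unchanged.

**Step 6**
Reactants: 8 2-[(1R,6R)-3-methyl-6-(propan-2-yl)cyclohex-2-en-1-yl]ethan-1-ol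
Product: 9 2-[(1R,6R)-3-methyl-6-(propan-2-yl)cyclohex-2-en-1-yl]acetaldehyde
Conditions: Dess–Martin periodinane, CH2Cl2, 0 °C → rt
Reagents that add atoms: none
Why: Dess–Martin oxidation takes the primary alcohol to the aldehyde under neutral conditions, without over-oxidation and without migration of the ring double bond.

**Step 7**
Reactants: 9 2-[(1R,6R)-3-methyl-6-(propan-2-yl)cyclohex-2-en-1-yl]acetaldehyde
Product: 10 (3R,4R)-1-methyl-4-(propan-2-yl)-3-(prop-2-yn-1-yl)cyclohex-1-ene
Conditions: dimethyl (1-diazo-2-oxopropyl)phosphonate, K2CO3, MeOH, 0 °C → rt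
Reagents that add atoms: dimethyl (1-diazo-2-oxopropyl)phosphonate, CC(=O)C(=[N+]=[N-])P(=O)(OC)OC
Why: Ohira–Bestmann variant of the Seyferth–Gilbert homologation, in which the diazomethylphosphonate anion released by methanolysis olefinates the aldehyde and loss of N2 with 1,2-hydride shift gives the terminal alkyne one carbon longer, the stereocentre lying β to the aldehyde and therefore not at risk.

**Step 8**
Reactants: 11 (E)-cinnamaldehyde
Product: 12 (1E,2E)-cinnamaldehyde oxime
Conditions: NH2OH·HCl, NaOAc, EtOH/H2O, rt
Reagents that add atoms: hydroxylamine hydrochloride, NO.Cl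
Why: Condensation of the aldehyde with hydroxylamine gives the aldoxime and leaves the E-styryl double bond unchanged.

**Step 9**
Reactants: 12 (1E,2E)-cinnamaldehyde oxime
Product: 13 (1Z,2E)-N-hydroxy-3-phenylprop-2-enimidoyl chloride
Conditions: N-chlorosuccinimide, DMF, rt
Reagents that add atoms: N-chlorosuccinimide, O=C1CCC(=O)N1Cl
Why: C-chlorination of an aldoxime with N-chlorosuccinimide in DMF is the standard entry to hydroximoyl chlorides and should spare the conjugated alkene at ambient temperature; the crude chloride is used directly.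

**Step 10**
Reactants: 10 (3R,4R)-1-methyl-4-(propan-2-yl)-3-(prop-2-yn-1-yl)cyclohex-1-ene; 13 (1Z,2E)-N-hydroxy-3-phenylprop-2-enimidoyl chloride
Product: 15 5-{[(1R,6R)-3-methyl-6-(propan-2-yl)cyclohex-2-en-1-yl]methyl}-3-[(E)-2-phenylethenyl]-1,2-oxazole, via (E)-cinnamonitrile oxide 14 (not isolated)
Conditions: 13 (2 equiv), Et3N (2.2 equiv, syringe pump over 10 h), CH2Cl2, 0 °C → rt
Reagents that add atoms: none
Why: Triethylamine removes HCl from 13 to release the nitrile oxide 14 at low stationary concentration, and 14 adds to the terminal alkyne of 10 in a concerted, asynchronous, suprafacial [3+2] (Huisgen 1,3-dipolar) cycloaddition that forms the C–C bond (dipole carbon to the terminal CH, future pyrone C6–C5) and the C–O bond (dipole oxygen to the internal alkyne carbon, future C4–O) together. The closest known reaction type is the cycloaddition of aryl or alkenyl nitrile oxides with terminal alkyl alkynes, which gives 3,5-disubstituted isoxazoles directly at the aromatic oxidation level. The isoxazole ring is closed by intermolecular cycloaddition (C, N and O from the dipole, two carbons from the alkyne), not by cyclisation of a chain. No stereocentre is created, and the two allylic stereocentres of 10 lie outside the reacting π-system and should be untouched at ambient temperature under weakly basic conditions. The step needs regioselectivity, secured by the monosubstituted alkyne whose unhindered terminal carbon bonds to the dipole carbon, and chemoselectivity over the ring alkene, secured by the low dipolarophilicity of that hindered trisubstituted double bond. Slow addition of base and an excess of 13 are used because dimerisation of 14 to the furoxan is the main competing path.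

**Step 11**
Reactants: 15 5-{[(1R,6R)-3-methyl-6-(propan-2-yl)cyclohex-2-en-1-yl]methyl}-3-[(E)-2-phenylethenyl]-1,2-oxazole
Product: 17 methyl 2-[(1R,6R)-3-methyl-6-(propan-2-yl)cyclohex-2-en-1-yl]-2-{3-[(E)-2-phenylethenyl]-1,2-oxazol-5-yl}acetate (both epimers at the new centre), via lithiated isoxazole 16 (not isolated)
Conditions: LiN(iPr)2 (1.1 equiv), THF, −78 °C; then cannulated into ClCO2Me (3 equiv), THF, −78 °C
Reagents that add atoms: methyl chloroformate, COC(=O)Cl
Why: Lateral lithiation of a 5-alkylisoxazole removes a proton from the CH2 on isoxazole C5 (stabilised by the ring C=N–O), and C-acylation of this carbanion under inverse addition installs the future pyrone C2, the new stereocentre forming without control, which is harmless because that carbon becomes sp2 in the pyrone.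

**Step 12**
Reactants: 17 methyl 2-[(1R,6R)-3-methyl-6-(propan-2-yl)cyclohex-2-en-1-yl]-2-{3-[(E)-2-phenylethenyl]-1,2-oxazol-5-yl}acetate
Product: 18 methyl (4Z,6E)-5-amino-2-[(1R,6R)-3-methyl-6-(propan-2-yl)cyclohex-2-en-1-yl]-3-oxo-7-phenylhepta-4,6-dienoate
Conditions: Mo(CO)6 (1 equiv), MeCN/H2O, 80 °C
Reagents that add atoms: none
Why: Mo(CO)6 in wet acetonitrile effects the established reductive cleavage of the isoxazole N–O bond to the Z β-enaminone, with water as proton source, and tolerates the alkenes, the styryl group and the ester.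

**Step 13**
Reactants: 18 methyl (4Z,6E)-5-amino-2-[(1R,6R)-3-methyl-6-(propan-2-yl)cyclohex-2-en-1-yl]-3-oxo-7-phenylhepta-4,6-dienoate
Product: 19 methyl (6E)-2-[(1R,6R)-3-methyl-6-(propan-2-yl)cyclohex-2-en-1-yl]-3,5-dioxo-7-phenylhept-6-enoate (largely enolised)
Conditions: 1 M HCl (aq), THF, 0 °C → rt
Reagents that add atoms: water, O
Why: Acid hydrolysis of the vinylogous amide (C-protonation to the iminium ion, addition of water, loss of ammonia) unveils the 1,3-diketone and supplies the oxygen that becomes the ring O1, while the acidic medium keeps nitrogen protonated so that it cannot attack the ester, and the acid is kept dilute and cold to spare the ring alkene.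

**Step 14**
Reactants: 19 methyl (6E)-2-[(1R,6R)-3-methyl-6-(propan-2-yl)cyclohex-2-en-1-yl]-3,5-dioxo-7-phenylhept-6-enoate
Product: 20 4-hydroxy-3-[(1R,6R)-3-methyl-6-(propan-2-yl)cyclohex-2-en-1-yl]-6-[(E)-2-phenylethenyl]-2H-pyran-2-one (CNP0362785.1)
Conditions: DBU (1.5 equiv), toluene, 80 °C; then cold 0.5 M HCl wash
Reagents that add atoms: none
Why: Base-mediated lactonisation of a 3,5-dioxo ester, in which the enolate oxygen of the C5 ketone attacks the ester carbonyl (6-exo-trig acyl substitution) with loss of methanol, is the standard closure of triketide esters to 4-hydroxy-2-pyrones and converts the epimeric C3 centre into an sp2 carbon.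

**Compound list**

1 | 3-methylbutanal (isovaleraldehyde) | CC(C)CC=O | starting material
2 | but-3-en-2-one (methyl vinyl ketone) | CC(=O)C=C | starting material
3 | (2R)-5-oxo-2-(propan-2-yl)hexanal | O=C[C@@H](C(C)C)CCC(C)=O | intermediate
4 | (4R)-4-(propan-2-yl)cyclohex-2-en-1-one, (R)-cryptone | O=C1C=C[C@@H](C(C)C)CC1 | intermediate
5 | bromomagnesium (3R,4R)-3-ethenyl-4-(propan-2-yl)cyclohex-1-en-1-olate | Br[Mg]OC1=C[C@H](C=C)[C@@H](C(C)C)CC1 | intermediate (not isolated)
6 | (3R,4R)-3-ethenyl-4-(propan-2-yl)cyclohex-1-en-1-yl trifluoromethanesulfonate | O=S(=O)(OC1=C[C@H](C=C)[C@@H](C(C)C)CC1)C(F)(F)F | intermediate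
7 | (3R,4R)-3-ethenyl-1-methyl-4-(propan-2-yl)cyclohex-1-ene | CC1=C[C@H](C=C)[C@@H](C(C)C)CC1 | intermediate
8 | 2-[(1R,6R)-3-methyl-6-(propan-2-yl)cyclohex-2-en-1-yl]ethan-1-ol | CC1=C[C@H](CCO)[C@@H](C(C)C)CC1 | intermediate
9 | 2-[(1R,6R)-3-methyl-6-(propan-2-yl)cyclohex-2-en-1-yl]acetaldehyde | CC1=C[C@H](CC=O)[C@@H](C(C)C)CC1 | intermediate
10 | (3R,4R)-1-methyl-4-(propan-2-yl)-3-(prop-2-yn-1-yl)cyclohex-1-ene | CC1=C[C@H](CC#C)[C@@H](C(C)C)CC1 | intermediate
11 | (E)-cinnamaldehyde | O=C/C=C/c1ccccc1 | starting material
12 | (1E,2E)-cinnamaldehyde oxime | O/N=C/C=C/c1ccccc1 | intermediate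
13 | (1Z,2E)-N-hydroxy-3-phenylprop-2-enimidoyl chloride | O/N=C(\Cl)/C=C/c1ccccc1 | intermediate
14 | (E)-cinnamonitrile oxide | [O-][N+]#C/C=C/c1ccccc1 | intermediate (not isolated)
15 | 5-{[(1R,6R)-3-methyl-6-(propan-2-yl)cyclohex-2-en-1-yl]methyl}-3-[(E)-2-phenylethenyl]-1,2-oxazole | CC1=C[C@H](Cc2cc(/C=C/c3ccccc3)no2)[C@@H](C(C)C)CC1 | intermediate
16 | 15 lithiated at the CH2 on isoxazole C5 | CC1=C[C@H](C([Li])c2cc(/C=C/c3ccccc3)no2)[C@@H](C(C)C)CC1 | intermediate (not isolated)
17 | methyl 2-[(1R,6R)-3-methyl-6-(propan-2-yl)cyclohex-2-en-1-yl]-2-{3-[(E)-2-phenylethenyl]-1,2-oxazol-5-yl}acetate (both epimers at C2 of the acetate) | CC1=C[C@H](C(C(=O)OC)c2cc(/C=C/c3ccccc3)no2)[C@@H](C(C)C)CC1 | intermediate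
18 | methyl (4Z,6E)-5-amino-2-[(1R,6R)-3-methyl-6-(propan-2-yl)cyclohex-2-en-1-yl]-3-oxo-7-phenylhepta-4,6-dienoate | CC1=C[C@H](C(C(=O)OC)C(=O)/C=C(\N)/C=C/c2ccccc2)[C@@H](C(C)C)CC1 | intermediate
19 | methyl (6E)-2-[(1R,6R)-3-methyl-6-(propan-2-yl)cyclohex-2-en-1-yl]-3,5-dioxo-7-phenylhept-6-enoate | CC1=C[C@H](C(C(=O)OC)C(=O)CC(=O)/C=C/c2ccccc2)[C@@H](C(C)C)CC1 | intermediate
20 | 4-hydroxy-3-[(1R,6R)-3-methyl-6-(propan-2-yl)cyclohex-2-en-1-yl]-6-[(E)-2-phenylethenyl]-2H-pyran-2-one | CC1=C[C@H](c2c(O)cc(/C=C/c3ccccc3)oc2=O)[C@@H](C(C)C)CC1 | target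

**Step count**

Total: 14 steps. Longest linear sequence: 12 steps (steps 1–7 and 10–14, from 3-methylbutanal); the dipole branch (steps 8 and 9) has 2 steps.

**Steps most likely to fail**

Step 10. The nitrile oxide may dimerise to the furoxan faster than it adds to an unactivated alkyl alkyne, so that the alkyne is recovered. The fallback builds the same isoxazole without a dipole and sets out from alkyne 10. Deprotonation with n-BuLi (THF, −78 °C) and addition to cinnamaldehyde 11 would give the propargylic alcohol (1E)-6-[(1R,6R)-3-methyl-6-(propan-2-yl)cyclohex-2-en-1-yl]-1-phenylhex-1-en-4-yn-3-ol F1 as both carbinol epimers. MnO2 in CH2Cl2 would oxidise it to the ynone (1E)-6-[(1R,6R)-3-methyl-6-(propan-2-yl)cyclohex-2-en-1-yl]-1-phenylhex-1-en-4-yn-3-one F2. Hydroxylamine hydrochloride in pyridine would give the ynone oxime F3. AuCl3-catalysed 5-endo-dig cycloisomerisation of the oxime oxygen onto the alkyne would then come back to the route at isoxazole 15. The regiochemistry is fixed because nitrogen sits on the styryl-bearing carbon from the start.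

Step 11. Proton transfer from the newly formed, more acidic ester to unreacted carbanion may stall conversion, and the ester enolate may be acylated a second time. The fallback sets out from isoxazole 15 and changes the electrophile class. The anion 16 would be quenched with CO2 (THF, −78 °C, then acid work-up) to give the carboxylic acid 2-[(1R,6R)-3-methyl-6-(propan-2-yl)cyclohex-2-en-1-yl]-2-{3-[(E)-2-phenylethenyl]-1,2-oxazol-5-yl}acetic acid F4. Its lithium carboxylate cannot be acylated again and is a much weaker carbon acid. Esterification with (trimethylsilyl)diazomethane in MeOH/toluene would come back to the route at ester 17.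

Step 13. During hydrolysis the free amino group may attack the neighbouring ester (lactam formation to a pyridone), or the β-keto ester may be cleaved and decarboxylated before the diketone is released. The fallback removes nitrogen before any ester is present and sets out from isoxazole 15. Mo(CO)6 in MeCN/H2O would give the ester-free enaminone (1E,3Z)-3-amino-6-[(1R,6R)-3-methyl-6-(propan-2-yl)cyclohex-2-en-1-yl]-1-phenylhexa-1,3-dien-5-one F5. Hydrolysis with 1 M HCl in THF would give the β-diketone (1E)-6-[(1R,6R)-3-methyl-6-(propan-2-yl)cyclohex-2-en-1-yl]-1-phenylhex-1-ene-3,5-dione F6, in which no lactam can form. The 1,3-diketone dianion (LiN(iPr)2, 3 equiv, THF, −78 → 0 °C) would then be acylated with dimethyl carbonate at its terminal carbanion, the CH2 next to the terpene ring, since the cinnamoyl side has no enolisable position. This comes back to the route at diketo ester 19.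

**Further compounds**

F1 | step 10 | (1E)-6-[(1R,6R)-3-methyl-6-(propan-2-yl)cyclohex-2-en-1-yl]-1-phenylhex-1-en-4-yn-3-ol (both carbinol epimers) | CC1=C[C@H](CC#CC(O)/C=C/c2ccccc2)[C@@H](C(C)C)CC1
F2 | step 10 | (1E)-6-[(1R,6R)-3-methyl-6-(propan-2-yl)cyclohex-2-en-1-yl]-1-phenylhex-1-en-4-yn-3-one | CC1=C[C@H](CC#CC(=O)/C=C/c2ccccc2)[C@@H](C(C)C)CC1
F3 | step 10 | (1E)-6-[(1R,6R)-3-methyl-6-(propan-2-yl)cyclohex-2-en-1-yl]-1-phenylhex-1-en-4-yn-3-one oxime | CC1=C[C@H](CC#CC(=NO)/C=C/c2ccccc2)[C@@H](C(C)C)CC1
F4 | step 11 | 2-[(1R,6R)-3-methyl-6-(propan-2-yl)cyclohex-2-en-1-yl]-2-{3-[(E)-2-phenylethenyl]-1,2-oxazol-5-yl}acetic acid (both epimers at C2) | CC1=C[C@H](C(C(=O)O)c2cc(/C=C/c3ccccc3)no2)[C@@H](C(C)C)CC1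
F5 | step 13 | (1E,3Z)-3-amino-6-[(1R,6R)-3-methyl-6-(propan-2-yl)cyclohex-2-en-1-yl]-1-phenylhexa-1,3-dien-5-one | CC1=C[C@H](CC(=O)/C=C(\N)/C=C/c2ccccc2)[C@@H](C(C)C)CC1
F6 | step 13 | (1E)-6-[(1R,6R)-3-methyl-6-(propan-2-yl)cyclohex-2-en-1-yl]-1-phenylhex-1-ene-3,5-dione | CC1=C[C@H](CC(=O)CC(=O)/C=C/c2ccccc2)[C@@H](C(C)C)CC1
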